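## Structural features

The target is a flavanone. Ring A (a benzene ring) is fused to ring C (a dihydropyranone), and ring B, a 3-hydroxy-4-methoxyphenyl group, sits on C2, the only stereocentre, which is S. Ring A is a fully differentiated acylphloroglucinol: O1 at C8a, hydroxyls at C5 and C7, hydrogen at C8, and at C6 an (E)-3,7-dimethylocta-2,6-dienyl (geranyl) chain bound through its primary carbon C1''. C2 is a benzylic ether carbon β to the C4 ketone with no neighbouring stereocentre. It is lost by retro-oxa-Michael opening to the 2'-hydroxychalcone whenever a ring A phenoxide or the C3 enolate is formed, so base and hot basic solvents must be avoided. The geranyl chain is the second fragile element: its 2'',3''-alkene lies ortho to two phenols and adds them under acid to give chromans, it can lose its geometry in allyl-metal intermediates, and it excludes hydrogenolysis. The three hydroxyls differ: the 7-OH is the most acidic, the 3'-OH is an ordinary phenol, and the 5-OH is chelated to the C4 carbonyl and inert to mild silylation. The real difficulty is to attach the chain to carbon at C6 rather than at C8 or at oxygen, through C1'' and with the E geometry kept, without disturbing C2. The key step exploits the fact that C6 is the only ring A C–H ortho to the chelated 5-hydroxyl. It can therefore be iodinated selectively, and the C6–I bond can be exchanged for C6–C1'' by a neutral palladium-catalysed coupling.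

## Logic of the disconnections

**7 to 6.** The O–H bonds at O7 and O3' of 7 are traced back to O–Si bonds in 6. The two reactive phenols must be masked while ring A is functionalised, and silyl ethers are the masks that come off close to neutrality. Nothing is gained in skeleton, since 6 already has every carbon of 7. The demand on the forward step is that cleavage be buffered, so that neither a phenoxide (ring C opening, loss of C2) nor a strong acid (phenol addition to the 2'',3''-alkene) appears.

**6 to 3 and 5.** The bond cut is C6–C1''. It is the only carbon–carbon bond of 6 that is not already present in a purchasable flavanone and a purchasable C10 chain. Cutting it turns the C-geranylation of an ambident polyphenol into a cross-coupling whose site is dictated by a halogen. The gain is full convergence: 3 carries C2 and all three rings, and 5 carries the E-alkene. The forward step must be base-free, must join through the primary allyl carbon and must keep the E geometry. The aryl iodide and allylstannane polarity is chosen for that reason. The 5-hydroxyl of 3 is left free on purpose: chelation keeps it inert, and it is needed for the next disconnection.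

**3 to 2.** The bond cut is C6–I. With O7 capped and O5 free and chelated, electrophilic iodination is biased to C6 over the equally activated C8. The gain is the removal of the halogen, leaving a simple protected natural product. The forward step must stop at mono-iodination at C6 and must run under neutral conditions, so that the activated 7-O-silyl ether and C2 survive.

**2 to 1.** The bonds cut are O7–Si and O3'–Si. The three hydroxyls of 1 are told apart by their intrinsic reactivity, so no extra differentiation steps are needed. The gain is arrival at 1, which supplies C2 in the S configuration. The forward step must stop at the bis-silyl ether and use a base too weak to open ring C.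

**5 to 4.** The bond cut is C1''–Sn. A stannyl anion displaces the primary allylic bromide of 4, which already has the E-alkene. The gain is a one-step branch from a commercial halide. The forward step must substitute at the primary carbon without allylic transposition and without loss of geometry, and 5 must be purified without acid.

## Other disconnections considered

**Alternative 1:** The cut is the aryl ether bond O1–C8a of ring C. In the forward direction the secondary benzylic alcohol of the open-chain aryl bromide A2 would be joined to C8a by Pd(OAc)2, a bulky di-tert-butyl biaryl phosphine and Cs2CO3, an intramolecular Buchwald–Hartwig-type etherification, to give chroman A1 as a pair of C4 epimers.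

- In its favour: the C2–O bond is never broken, so a configuration set earlier by asymmetric synthesis is carried over unchanged.
- In its favour: C4 is at the alcohol oxidation level during closure, so the retro-oxa-Michael pathway that threatens C2 in a flavanone does not exist at that stage.
- Better than the chosen plan on one point: the geranyl group would be placed on a simple arene between two alkoxymethoxy groups, which is regiochemically unambiguous. The chosen plan relies on a kinetic preference in the iodination of 2.
- Against it: the alkoxide on divalent palladium carries a β-hydrogen at C2, so β-hydride elimination (oxidation of the carbinol carbon, reduction of the C–Br bond) competes with C–O reductive elimination, especially for a six-membered closure onto an electron-rich ring.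
- Against it: after the key step three more operations are needed: removal of the C4 silyl ether, oxidation to the ketone and cleavage of three methoxymethyl ethers. The last needs acid in the presence of a geranyl group flanked by two phenols.
- Comparison: the key step is as well understood as the Stille coupling. However, A2 must be built over many steps and C2 must be made rather than bought, so the sequence would be at least twice as long as the five steps chosen here, and its endgame is less safe.

**Alternative 2:** Ring A is cut into a four-carbon and a two-carbon component across C8–C8a, C5–C6, C7–C8 and C4a–C5. In the forward direction irradiation of the dihydropyranone diazo ketone A4 starts a Wolff rearrangement in which C8a migrates to the carbene carbon. A ketene–alkyne [2+2] addition with siloxyalkyne A5, a 4π ring opening and a 6π electrocyclisation follow. Tautomerisation then gives phenol A3 (a Danheiser-type benzannulation).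

- Better than the chosen plan: the substitution pattern follows from the mechanism. The ketene carbon becomes C5 with its hydroxyl, the oxygen-bearing alkyne carbon becomes C7, and the geranyl-bearing carbon must lie between them, so the C6 versus C8 question does not arise.
- Equal or better: the chain never meets an allyl-palladium intermediate, so its geometry is not at risk, and no tin is used.
- Equal: A3 differs from 6 only in the silyl groups, so the endgame is the same single fluoride step.
- Against it: A4 has to be made enantioselectively and then acylated and diazotised over several steps. Its C2 is already β to a ketone and is exposed to ring opening in each basic operation.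
- Against it: A5 is a sensitive skipped enyne ynol ether.
- Against it: the ketene formed from A4 is part of a push–pull vinylogous ester, so the cycloaddition and the 6π closure are less assured than with simple vinylketenes. The ketene may also add to the electron-rich 6'',7''-alkene, and the aryl ketone product absorbs the light.
- Comparison: each fragment needs several steps, so the total would be roughly twice that of the chosen route, and the key step carries more mechanistic uncertainty.

**Alternative 3:** The cut is C2–C3 of ring C. In the forward direction the enantiomer of Rh2(PTTL)4 appropriate for the S flavanone would decompose the aryl diazomethyl ketone A7. The divalent rhodium carbenoid would insert into one of the two enantiotopic C–H bonds of the benzyloxy methylene (a 1,6-insertion), closing ring C and creating C2 in A6.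

- Better than the chosen plan: ring closure and stereocentre arise in one catalytic step, and the configuration is set by the catalyst. The plan does not depend on the optical purity of a purchased natural product and would give either enantiomer.
- Equal: A6 loses its three silyl ethers in one fluoride step, so the endgame is the same length.
- Against it: a carbenoid carrying only an acceptor group is unselective. It can attack the ether oxygen (oxonium ylide formation and 1,2-shift, contracting the ring to five members), cyclopropanate the two trisubstituted alkenes of the chain, or add to the electron-rich arenes.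
- Against it: six-membered insertion is less favoured than the usual five-membered mode, and asymmetric induction with acceptor-only carbenoids is generally lower than with the donor–acceptor carbenoids for which this catalyst family is best suited.
- Against it: A7 requires a geranylated, triply protected 2,4,6-trioxygenated benzoic acid and its conversion to a hindered diazo ketone with diazomethane.
- Comparison: the route would be longer (about eight to ten steps) and mechanistically riskier. Its one clear advantage is catalyst control of C2.

Key step: step 4

Assumption: (2S)-hesperetin is used at high enantiomeric purity, checked by chiral HPLC and upgraded before step 1 if needed, because commercial lots can be partly racemic and no later step can raise the optical purity.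

## Route

Step 1
Reactants: 1 (2S)-hesperetin
Product: 2 (2S)-7-(tert-butyldimethylsilyloxy)-2-[3-(tert-butyldimethylsilyloxy)-4-methoxyphenyl]-5-hydroxychroman-4-one
Conditions: TBSCl (2.2 equiv), imidazole (4.5 equiv), DMF, 0 °C → rt
Reagents that add atoms: tert-butyldimethylsilyl chloride, CC(C)(C)[Si](C)(C)Cl
Why: Imidazole-mediated silylation of phenols; the acidic 7-OH and the 3'-OH react, while the 5-OH, locked in a hydrogen bond to the C4 carbonyl, should stay free with this stoichiometry. Imidazole is too weak a base to open ring C, so C2 is not touched.

Step 2
Reactants: 2 (2S)-7-(tert-butyldimethylsilyloxy)-2-[3-(tert-butyldimethylsilyloxy)-4-methoxyphenyl]-5-hydroxychroman-4-one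
Product: 3 (2S)-7-(tert-butyldimethylsilyloxy)-2-[3-(tert-butyldimethylsilyloxy)-4-methoxyphenyl]-5-hydroxy-6-iodochroman-4-one
Conditions: NIS (1.05 equiv), DMF, 0 °C → rt, dark
Reagents that add atoms: N-iodosuccinimide, O=C1CCC(=O)N1I
Why: Electrophilic aromatic iodination; in 5-hydroxy-7-alkoxy flavonoids the free chelated 5-hydroxyl directs the electrophile to its ortho carbon C6, whereas C8 is attacked when O5 is capped. Ring B, an aryl ether without a free phenol, is far less activated, and the neutral medium spares the silyl ethers and C2.

Step 3
Reactants: 4 geranyl bromide
Product: 5 (E)-geranyltributylstannane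
Conditions: Bu3SnH, LiN(i-Pr)2, THF, 0 °C; then 4, −78 °C → rt; distillation or neutral alumina
Reagents that add atoms: tributyltin hydride, CCCC[SnH](CCCC)CCCC (lithiated in the flask to tributylstannyllithium, [Li][Sn](CCCC)(CCCC)CCCC)
Why: SN2 displacement of a primary allylic bromide by a stannyl anion; attack at the unhindered CH2 rather than at the fully substituted terminus leaves the trisubstituted alkene and its E geometry untouched. Acid-free purification avoids a 1,3-shift of tin.

Step 4
Reactants: 3 (2S)-7-(tert-butyldimethylsilyloxy)-2-[3-(tert-butyldimethylsilyloxy)-4-methoxyphenyl]-5-hydroxy-6-iodochroman-4-one; 5 (E)-geranyltributylstannane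
Product: 6 (2S)-7-(tert-butyldimethylsilyloxy)-2-[3-(tert-butyldimethylsilyloxy)-4-methoxyphenyl]-6-[(2E)-3,7-dimethylocta-2,6-dien-1-yl]-5-hydroxychroman-4-one
Conditions: Pd(PPh3)4 (10 mol %), 5 (1.5 equiv), degassed amine-free DMF, 80 °C, dark
Reagents that add atoms: none
Why: In this Migita–Kosugi–Stille allylation zerovalent palladium adds oxidatively to the C6–I bond of 3, the only carbon–halogen bond present, to give an arylpalladium iodide (divalent palladium). The allyl group of 5 is then transferred from tin to palladium with loss of Bu3SnI, and reductive elimination from the aryl(η3-geranyl)palladium complex joins C6 to the unsubstituted terminus C1''. The closest known reaction type is the Pd(PPh3)4-catalysed coupling of aryl iodides, including iodinated 5-hydroxy-7-alkoxyflavonoids, with prenyl- and geranyltributylstannanes. No ring is closed and no stereocentre is created; C2 is carried through, and since the medium holds neither base nor fluoride, neither retro-oxa-Michael opening of ring C nor loss of the silyl ethers is expected. Site selectivity is fixed beforehand by the position of the iodine. Linear rather than branched attachment is secured by the crowded aryl ligand, flanked by the C5 hydroxyl and the C7 silyl ether, which cannot easily reach the fully substituted terminus C3''. Retention of the E geometry requires reductive elimination to outpace syn–anti exchange of the η3-allyl, an exchange that must pass through a σ-complex at the tertiary carbon C3'' and is therefore slow. The chelated 5-hydroxyl is a poor nucleophile and there is no allyl electrophile in the flask, so O-allylation is not expected.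

Step 5
Reactants: 6 (2S)-7-(tert-butyldimethylsilyloxy)-2-[3-(tert-butyldimethylsilyloxy)-4-methoxyphenyl]-6-[(2E)-3,7-dimethylocta-2,6-dien-1-yl]-5-hydroxychroman-4-one
Product: 7 (2S)-6-[(2E)-3,7-dimethylocta-2,6-dien-1-yl]-5,7-dihydroxy-2-(3-hydroxy-4-methoxyphenyl)chroman-4-one (6-geranylhesperetin, the target)
Conditions: Bu4NF (2.4 equiv), AcOH (3 equiv), THF, 0 °C
Reagents that add atoms: none
Why: Fluoride-induced cleavage of two aryl silyl ethers; acetic acid protonates each phenoxide as it forms, so the retro-oxa-Michael opening that would racemise C2 has no anion to start from. The buffer is far too weak an acid to add a phenol across the 2'',3''-alkene, which is why strongly acidic fluoride sources are avoided.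

## Compound list

1 | (2S)-hesperetin, (2S)-5,7-dihydroxy-2-(3-hydroxy-4-methoxyphenyl)chroman-4-one | COc1ccc([C@@H]2CC(=O)c3c(O)cc(O)cc3O2)cc1O | starting material
2 | (2S)-7-(tert-butyldimethylsilyloxy)-2-[3-(tert-butyldimethylsilyloxy)-4-methoxyphenyl]-5-hydroxychroman-4-one | COc1ccc([C@@H]2CC(=O)c3c(O)cc(O[Si](C)(C)C(C)(C)C)cc3O2)cc1O[Si](C)(C)C(C)(C)C | intermediate
3 | (2S)-7-(tert-butyldimethylsilyloxy)-2-[3-(tert-butyldimethylsilyloxy)-4-methoxyphenyl]-5-hydroxy-6-iodochroman-4-one | COc1ccc([C@@H]2CC(=O)c3c(cc(O[Si](C)(C)C(C)(C)C)c(I)c3O)O2)cc1O[Si](C)(C)C(C)(C)C | intermediate
4 | geranyl bromide, (2E)-1-bromo-3,7-dimethylocta-2,6-diene | CC(C)=CCC/C(C)=C/CBr | starting material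
5 | (E)-geranyltributylstannane, tributyl[(2E)-3,7-dimethylocta-2,6-dien-1-yl]stannane | CCCC[Sn](CCCC)(CCCC)C/C=C(\C)CCC=C(C)C | intermediate
6 | (2S)-7-(tert-butyldimethylsilyloxy)-2-[3-(tert-butyldimethylsilyloxy)-4-methoxyphenyl]-6-[(2E)-3,7-dimethylocta-2,6-dien-1-yl]-5-hydroxychroman-4-one | COc1ccc([C@@H]2CC(=O)c3c(cc(O[Si](C)(C)C(C)(C)C)c(C/C=C(\C)CCC=C(C)C)c3O)O2)cc1O[Si](C)(C)C(C)(C)C | intermediate
7 | (2S)-6-[(2E)-3,7-dimethylocta-2,6-dien-1-yl]-5,7-dihydroxy-2-(3-hydroxy-4-methoxyphenyl)chroman-4-one | COc1ccc([C@@H]2CC(=O)c3c(cc(O)c(C/C=C(\C)CCC=C(C)C)c3O)O2)cc1O | target

## Step count and least certain steps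

Total step count: 5. Longest linear sequence: 4 steps (1 → 2 → 3 → 6 → 7); step 3 is a one-step branch that supplies 5.

**Step 4 (key step).**
- What may go wrong: oxidative addition into the electron-rich C–I bond, flanked on both sides, may be slow, so hydrodeiodination competes. The η3-geranyl palladium intermediate may equilibrate before a slow reductive elimination from the crowded aryl complex, giving attachment through C3'' or loss of the E geometry. The activated 7-O-silyl ether may also be lost in hot DMF.
- Fallback: reverse the polarity of the coupling, starting from 3. Stannylation with Me3SnSnMe3 and Pd(PPh3)4 in toluene at 90 °C should give the 6-trimethylstannyl flavanone F1. F1 would then be coupled with geranyl bromide 4 using Pd2(dba)3 in THF at 50 °C, returning to the route at 6.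
- Why it differs: the chain enters as an allyl electrophile. Zerovalent palladium adds to the primary allylic bromide at low temperature, and the aryl group is delivered from tin to the less hindered allyl terminus, a known mode of allyl halide–arylstannane coupling that keeps the alkene geometry. It remains base-free, so C2 is as safe as in the main route.

**Step 2.**
- What may go wrong: loss of site control between C6 and C8, or a second iodination. This is most likely if the activated 7-O-silyl ether is partly cleaved during the reaction, which removes the bias provided by a capped O7 next to a free O5. The position of the iodine is to be checked by HMBC from the chelated hydroxyl proton.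
- Fallback: carry out the iodination on small, robust alkoxymethyl ethers and exchange the masks before any geranyl group is present, starting from 1. MOMCl and i-Pr2NEt in CH2Cl2 at 0 °C should give the 7,3'-bis(methoxymethyl) ether F2. NIS in DMF should give its 6-iodide F3. HCl in MeOH at 40 °C, harmless at this stage because no acid-sensitive chain is present, should give 6-iodohesperetin F4. TBSCl and imidazole in DMF then silylate O7 and O3', returning to the route at 3.

**Step 3.**
- What may go wrong: substitution with allylic transposition, or electron-transfer pathways from the stannyl anion to the allylic bromide. These lead to dimerisation of the chain and erosion of the E geometry. A 1,3-shift of tin during purification is also possible.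
- Fallback: change from SN2 displacement by a stannyl anion to palladium-catalysed allylic substitution, starting from 4. KOAc in DMF should give geranyl acetate F5. Et2AlSnBu3 with catalytic Pd(PPh3)4 in THF should then deliver tin to the primary terminus of the η3-allyl complex with the E geometry kept, returning to the route at 5.

## Further compounds

F1 | step 4 | (2S)-7-(tert-butyldimethylsilyloxy)-2-[3-(tert-butyldimethylsilyloxy)-4-methoxyphenyl]-5-hydroxy-6-(trimethylstannyl)chroman-4-one | COc1ccc([C@@H]2CC(=O)c3c(cc(O[Si](C)(C)C(C)(C)C)c([Sn](C)(C)C)c3O)O2)cc1O[Si](C)(C)C(C)(C)C
F2 | step 2 | (2S)-5-hydroxy-7-(methoxymethoxy)-2-[4-methoxy-3-(methoxymethoxy)phenyl]chroman-4-one | COc1ccc([C@@H]2CC(=O)c3c(O)cc(OCOC)cc3O2)cc1OCOC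
F3 | step 2 | (2S)-5-hydroxy-6-iodo-7-(methoxymethoxy)-2-[4-methoxy-3-(methoxymethoxy)phenyl]chroman-4-one | COc1ccc([C@@H]2CC(=O)c3c(cc(OCOC)c(I)c3O)O2)cc1OCOC
F4 | step 2 | (2S)-5,7-dihydroxy-2-(3-hydroxy-4-methoxyphenyl)-6-iodochroman-4-one (6-iodohesperetin) | COc1ccc([C@@H]2CC(=O)c3c(cc(O)c(I)c3O)O2)cc1O
F5 | step 3 | geranyl acetate, (2E)-3,7-dimethylocta-2,6-dien-1-yl acetate | CC(=O)OC/C=C(\C)CCC=C(C)C
A1 | alternative 1 | (2S)-4-(tert-butyldimethylsilyloxy)-6-[(2E)-3,7-dimethylocta-2,6-dien-1-yl]-5,7-bis(methoxymethoxy)-2-[4-methoxy-3-(methoxymethoxy)phenyl]chroman, both C4 epimers | COc1ccc([C@@H]2CC(O[Si](C)(C)C(C)(C)C)c3c(cc(OCOC)c(C/C=C(\C)CCC=C(C)C)c3OCOC)O2)cc1OCOC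
A2 | alternative 1 | (1S)-3-{6-bromo-3-[(2E)-3,7-dimethylocta-2,6-dien-1-yl]-2,4-bis(methoxymethoxy)phenyl}-3-(tert-butyldimethylsilyloxy)-1-[4-methoxy-3-(methoxymethoxy)phenyl]propan-1-ol, both C3 epimers | COc1ccc([C@@H](O)CC(O[Si](C)(C)C(C)(C)C)c2c(Br)cc(OCOC)c(C/C=C(\C)CCC=C(C)C)c2OCOC)cc1OCOC
A3 | alternative 2 | (2S)-6-[(2E)-3,7-dimethylocta-2,6-dien-1-yl]-5-hydroxy-7-(triisopropylsilyloxy)-2-[4-methoxy-3-(triisopropylsilyloxy)phenyl]chroman-4-one | COc1ccc([C@@H]2CC(=O)c3c(cc(O[Si](C(C)C)(C(C)C)C(C)C)c(C/C=C(\C)CCC=C(C)C)c3O)O2)cc1O[Si](C(C)C)(C(C)C)C(C)C
A4 | alternative 2 | (2S)-6-(2-diazoacetyl)-2-[4-methoxy-3-(triisopropylsilyloxy)phenyl]-2,3-dihydro-4H-pyran-4-one | COc1ccc([C@@H]2CC(=O)C=C(C(=O)C=[N+]=[N-])O2)cc1O[Si](C(C)C)(C(C)C)C(C)C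
A5 | alternative 2 | triisopropyl{[(4E)-5,9-dimethyldeca-4,8-dien-1-yn-1-yl]oxy}silane | CC(C)=CCC/C(C)=C/CC#CO[Si](C(C)C)(C(C)C)C(C)C
A6 | alternative 3 | (2S)-5,7-bis(tert-butyldimethylsilyloxy)-6-[(2E)-3,7-dimethylocta-2,6-dien-1-yl]-2-[4-methoxy-3-(tert-butyldimethylsilyloxy)phenyl]chroman-4-one | COc1ccc([C@@H]2CC(=O)c3c(cc(O[Si](C)(C)C(C)(C)C)c(C/C=C(\C)CCC=C(C)C)c3O[Si](C)(C)C(C)(C)C)O2)cc1O[Si](C)(C)C(C)(C)C
A7 | alternative 3 | 2-diazo-1-{2,4-bis(tert-butyldimethylsilyloxy)-3-[(2E)-3,7-dimethylocta-2,6-dien-1-yl]-6-[4-methoxy-3-(tert-butyldimethylsilyloxy)benzyloxy]phenyl}ethan-1-one | COc1ccc(COc2cc(O[Si](C)(C)C(C)(C)C)c(C/C=C(\C)CCC=C(C)C)c(O[Si](C)(C)C(C)(C)C)c2C(=O)C=[N+]=[N-])cc1O[Si](C)(C)C(C)(C)C
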